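The cyclohexane ring (primed locants; C-1′ bonded to the oxane, C-3′ = CHCl, C-4′ = CBr) is cut at C-1′–C-6′ and C-3′–C-4′. Both bonds are made in one flask from an open-chain epoxy silyl ether that carries an allyl group on the oxirane and the prenyl side chain: a copper-catalysed Grignard opening at the future C-1′ (inversion, freeing the tertiary oxygen on oxane C-2), then ring-closing metathesis to the C-3′=C-4′ alkene. The step exploits the O–C-2(oxane)–C-1′(cyclohexane) array, the imprint of an epoxide, and the vicinal trans-diaxial Cl/Br pair on C-3′/C-4′, the imprint of an alkene. The oxane and both ring halogens follow afterwards.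

Key step: step 6

Remark: unprimed locants number the oxane of the target (O-1, quaternary C-2, carbinol C-3, CHBr C-5, CMe2 C-6); compounds 1, 2, 4, 7, 8 and 13 are taken as commercially available.

Step 1
Reactants: 1 3-(trimethylsilyl)prop-2-ynal; 2 allyltributylstannane
Product: 3 (3R)-1-(trimethylsilyl)hex-5-en-1-yn-3-ol
Conditions: (R)-BINOL (20 mol%), Ti(OiPr)4 (10 mol%), 4 Å molecular sieves, CH2Cl2, −20 °C; aqueous NaHCO3 work-up
Reagents that add atoms: allyltributylstannane (2), C=CC[Sn](CCCC)(CCCC)CCCC
Why: Keck asymmetric allylation, in which the (R)-BINOL–titanium Lewis acid activates the non-enolisable ynal and directs allyl transfer to its Re face (the sense that gives R carbinols when the aldehyde substituent outranks allyl), so the future oxane C-3 is set here.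

Step 2
Reactants: 3 (3R)-1-(trimethylsilyl)hex-5-en-1-yn-3-ol; 4 2-methylbut-2-ene
Product: 6 (3R)-6-methylhept-5-en-1-yn-3-ol, via silyl enynol 5 (not isolated)
Conditions: second-generation Grubbs catalyst (3 mol%), 2-methylbut-2-ene/CH2Cl2, 40 °C; concentrate; K2CO3, MeOH, rt
Reagents that add atoms: 2-methylbut-2-ene (4), CC=C(C)C
Why: Olefin cross-metathesis with 2-methylbut-2-ene turns the terminal vinyl group into the prenyl-type alkene while the silyl cap keeps the alkyne out of enyne metathesis, and carbonate methanolysis then removes the C-silyl group without touching the carbinol stereocentre.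

Step 3
Reactants: 6 (3R)-6-methylhept-5-en-1-yn-3-ol; 7 methylmagnesium bromide; 8 allyl bromide
Product: 10 (5R,6Z)-2,6-dimethyldeca-2,6,9-trien-5-ol, via alkenylmagnesium alkoxide 9 (not isolated)
Conditions: MeMgBr (3.5 equiv), CuI (15 mol%), THF, 0 °C → rt; then allyl bromide (4 equiv), 0 °C → rt; aqueous work-up
Reagents that add atoms: methylmagnesium bromide (7), C[Mg]Br; allyl bromide (8), C=CCBr
Why: Copper-catalysed anti-carbomagnesiation of a propargylic alkoxide, in which the magnesium alkoxide sends methyl to the internal alkyne carbon and holds the new C–Mg bond cis to the carbinol in a five-membered chelate, followed by copper-mediated allylation with retention, which gives the Z-trisubstituted alkene and leaves the carbinol stereocentre unchanged.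

Step 4
Reactants: 10 (5R,6Z)-2,6-dimethyldeca-2,6,9-trien-5-ol
Product: 11 (1R)-4-methyl-1-[(2S,3R)-2-methyl-3-(prop-2-en-1-yl)oxiran-2-yl]pent-3-en-1-ol
Conditions: Ti(OiPr)4 (0.3 equiv), t-BuOOH (1.5 equiv, decane), 4 Å molecular sieves, CH2Cl2, −20 °C
Reagents that add atoms: tert-butyl hydroperoxide, CC(C)(C)OO
Why: Hydroxyl-directed titanium-catalysed epoxidation touches only the allylic alkene, and because the cis allyl group enforces the A(1,3)-minimised rotamer with the carbinol hydrogen in the alkene plane, oxygen should be delivered from the hydroxyl face to give the threo epoxy alcohol, which sets oxirane C-2 (S) and C-3 (R).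

Step 5
Reactants: 11 (1R)-4-methyl-1-[(2S,3R)-2-methyl-3-(prop-2-en-1-yl)oxiran-2-yl]pent-3-en-1-ol
Product: 12 triethylsilyl ether of 11, triethyl({(1R)-4-methyl-1-[(2R,3R)-2-methyl-3-(prop-2-en-1-yl)oxiran-2-yl]pent-3-en-1-yl}oxy)silane (same spatial arrangement; oxirane C-2 becomes R by priority change only)
Conditions: Et3SiCl (1.2 equiv), imidazole (2 equiv), CH2Cl2, 0 °C
Reagents that add atoms: chlorotriethylsilane, CC[Si](Cl)(CC)CC
Why: Imidazole-promoted silylation of the secondary hydroxyl creates no stereocentre and keeps this oxygen from competing as a nucleophile in the later bromoetherification.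

Step 6
Reactants: 12 triethylsilyl ether of 11; 13 4-bromo-2-methylbut-1-ene
Product: 16 (2R,3R)-6-methyl-2-[(1S)-4-methylcyclohex-3-en-1-yl]-3-[(triethylsilyl)oxy]hept-5-en-2-ol, via Grignard reagent 14 (not isolated), via acyclic triene alcohol 15 (not isolated)
Conditions: 13, Mg, THF (gives 14); 12, CuBr·SMe2 (15 mol%), THF, −30 → 0 °C; AcOH (to neutral), CH2Cl2, second-generation Grubbs catalyst (5 mol%), 40 °C
Reagents that add atoms: (3-methylbut-3-en-1-yl)magnesium bromide (14, made from 13 and Mg), C=C(C)CC[Mg]Br
Why: The Grignard reagent 14 is turned by CuBr·SMe2 into an organocopper species that opens the trisubstituted epoxide of 12 by SN2 attack at the secondary oxirane carbon C-3, anti to the C–O bond, which forms the C-1′–C-6′ bond with inversion and frees the tertiary alkoxide on the future oxane C-2; after neutralisation the ruthenium carbene loads onto the monosubstituted allyl alkene and closes onto the 1,1-disubstituted alkene, forming C-3′=C-4′ with loss of ethene. The closest known reaction types are the copper-catalysed Grignard opening of epoxides and ring-closing olefin metathesis, here telescoped in one flask. The six-membered carbocycle is closed by ring-closing metathesis of a 1,7-diene to an endocyclic trisubstituted alkene. The only new stereocentre, C-1′, is set by the stereospecific inversion at the epoxide carbon, so its S configuration relative to C-2 (R) is dictated by the Z geometry of 10 and the threo epoxidation of step 4. The step needs opening at oxirane C-3 and not C-2, which is secured because C-2 is fully substituted, and it needs chemoselective ring closure, which is secured because the prenyl alkene is trisubstituted and a poor metathesis partner while the alternative ring would be seven-membered.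

Step 7
Reactants: 16 (2R,3R)-6-methyl-2-[(1S)-4-methylcyclohex-3-en-1-yl]-3-[(triethylsilyl)oxy]hept-5-en-2-ol
Product: 17 triethyl({(2R,3R,5R)-5-bromo-2,6,6-trimethyl-2-[(1S)-4-methylcyclohex-3-en-1-yl]oxan-3-yl}oxy)silane
Conditions: 2,4,4,6-tetrabromocyclohexa-2,5-dienone (1.1 equiv), MeNO2, −20 → 0 °C
Reagents that add atoms: 2,4,4,6-tetrabromocyclohexa-2,5-dienone, O=C1C(Br)=CC(Br)(Br)C=C1Br
Why: Bromonium-induced 6-endo (Markovnikov) bromoetherification, in which Br+ transfer between the two trisubstituted alkenes is reversible but only the side-chain bromonium ion is trapped quickly, by the tertiary hydroxyl through a chair transition state with bromine equatorial, the C-2 methyl axial and the cyclohexenyl group equatorial, which should set C-5 as R, whereas capture of the ring bromonium ion would need a boat leading to a bicyclic ether.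

Step 8
Reactants: 17 triethyl({(2R,3R,5R)-5-bromo-2,6,6-trimethyl-2-[(1S)-4-methylcyclohex-3-en-1-yl]oxan-3-yl}oxy)silane
Product: 18 (1R,2R,4S)-4-{(2R,3R,5R)-5-bromo-2,6,6-trimethyl-3-[(triethylsilyl)oxy]oxan-2-yl}-2-chloro-1-methylcyclohexan-1-ol
Conditions: trichloroisocyanuric acid (0.36 equiv), acetone/H2O (4:1), 0 °C
Reagents that add atoms: trichloroisocyanuric acid, ClN1C(=O)N(Cl)C(=O)N(Cl)C1=O; water, O
Why: Chlorohydrin formation (cohalogenation) in which electrophilic chlorine adds axially to C-3′ on the face trans to the equatorial oxanyl group and water opens the chloronium ion at the tertiary C-4′ from the opposite face (Markovnikov, trans-diaxial, Fürst–Plattner rule), so the hydroxyl should end cis and the chlorine trans to the C-1′ substituent, as in the bromohydrin formation of 4-substituted 1-methylcyclohexenes.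

Step 9
Reactants: 18 (1R,2R,4S)-4-{(2R,3R,5R)-5-bromo-2,6,6-trimethyl-3-[(triethylsilyl)oxy]oxan-2-yl}-2-chloro-1-methylcyclohexan-1-ol
Product: 19 (2R,3R,5R)-5-bromo-2-[(1S,3R,4R)-4-bromo-3-chloro-4-methylcyclohexyl]-2,6,6-trimethyloxan-3-ol
Conditions: Me3SiBr (3 equiv), CH2Cl2, −40 → 0 °C; then MeOH, 0 °C
Reagents that add atoms: bromotrimethylsilane, C[Si](C)(C)Br
Why: SN1 substitution of the tertiary alcohol with neighbouring-group participation by the anti-periplanar axial chlorine, so that bromide enters axially on the face just vacated (retention, and also the thermodynamically preferred trans-diaxial Br/Cl arrangement with equatorial methyl, which makes the step stereoconvergent), while the HBr released on the methanol quench removes the triethylsilyl group.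

Compound list
1 | 3-(trimethylsilyl)prop-2-ynal | C[Si](C)(C)C#CC=O | starting material
2 | allyltributylstannane | C=CC[Sn](CCCC)(CCCC)CCCC | starting material
3 | (3R)-1-(trimethylsilyl)hex-5-en-1-yn-3-ol | C[Si](C)(C)C#C[C@H](O)CC=C | intermediate
4 | 2-methylbut-2-ene | CC=C(C)C | starting material
5 | (3R)-6-methyl-1-(trimethylsilyl)hept-5-en-1-yn-3-ol | C[Si](C)(C)C#C[C@H](O)CC=C(C)C | intermediate
6 | (3R)-6-methylhept-5-en-1-yn-3-ol | C#C[C@H](O)CC=C(C)C | intermediate
7 | methylmagnesium bromide | C[Mg]Br | starting material
8 | allyl bromide (3-bromoprop-1-ene) | C=CCBr | starting material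
9 | bromomagnesium (1Z,3R)-1-(bromomagnesio)-2,6-dimethylhepta-1,5-dien-3-olate (Mg on C-1 cis to the carbinol carbon) | Br[Mg]/C=C(/C)[C@H](O[Mg]Br)CC=C(C)C | intermediate
10 | (5R,6Z)-2,6-dimethyldeca-2,6,9-trien-5-ol | C=CC/C=C(/C)[C@H](O)CC=C(C)C | intermediate
11 | (1R)-4-methyl-1-[(2S,3R)-2-methyl-3-(prop-2-en-1-yl)oxiran-2-yl]pent-3-en-1-ol | C=CC[C@H]1O[C@@]1(C)[C@H](O)CC=C(C)C | intermediate
12 | triethyl({(1R)-4-methyl-1-[(2R,3R)-2-methyl-3-(prop-2-en-1-yl)oxiran-2-yl]pent-3-en-1-yl}oxy)silane | C=CC[C@H]1O[C@@]1(C)[C@H](O[Si](CC)(CC)CC)CC=C(C)C | intermediate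
13 | 4-bromo-2-methylbut-1-ene | C=C(C)CCBr | starting material
14 | (3-methylbut-3-en-1-yl)magnesium bromide | C=C(C)CC[Mg]Br | intermediate
15 | (5S,6R,7R)-2,6,10-trimethyl-5-(prop-2-en-1-yl)-7-[(triethylsilyl)oxy]undeca-1,9-dien-6-ol | C=CC[C@H](CCC(C)=C)[C@@](C)(O)[C@H](O[Si](CC)(CC)CC)CC=C(C)C | intermediate
16 | (2R,3R)-6-methyl-2-[(1S)-4-methylcyclohex-3-en-1-yl]-3-[(triethylsilyl)oxy]hept-5-en-2-ol | CC1=CC[C@H](CC1)[C@@](C)(O)[C@H](O[Si](CC)(CC)CC)CC=C(C)C | intermediate
17 | triethyl({(2R,3R,5R)-5-bromo-2,6,6-trimethyl-2-[(1S)-4-methylcyclohex-3-en-1-yl]oxan-3-yl}oxy)silane | CC1(C)O[C@](C)([C@@H]2CC=C(C)CC2)[C@H](O[Si](CC)(CC)CC)C[C@H]1Br | intermediate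
18 | (1R,2R,4S)-4-{(2R,3R,5R)-5-bromo-2,6,6-trimethyl-3-[(triethylsilyl)oxy]oxan-2-yl}-2-chloro-1-methylcyclohexan-1-ol | CC1(C)O[C@](C)([C@H]2CC[C@@](C)(O)[C@H](Cl)C2)[C@H](O[Si](CC)(CC)CC)C[C@H]1Br | intermediate
19 | (2R,3R,5R)-5-bromo-2-[(1S,3R,4R)-4-bromo-3-chloro-4-methylcyclohexyl]-2,6,6-trimethyloxan-3-ol | CC1(C)O[C@](C)([C@H]2CC[C@@](C)(Br)[C@H](Cl)C2)[C@H](O)C[C@H]1Br | target

Total step count: 9. Longest linear sequence: 9 steps (1 → 19).

Steps most likely to fail

Step 7. The bromonium ion may form on the ring alkene and be trapped across the ring by the tertiary hydroxyl, the side-chain closure may go 5-exo, or bromine may be delivered to the wrong face at C-5. The fallback changes the order of events so that no ring alkene is present during etherification. It sets out from 12: only the copper-catalysed opening with 14 is run and the triene alcohol 15 is isolated. Treatment of 15 with 2,4,4,6-tetrabromocyclohexa-2,5-dienone, where the only competitors of the prenyl alkene are a monosubstituted and a 1,1-disubstituted alkene, should give triethyl({(2R,3R,5R)-5-bromo-2,6,6-trimethyl-2-[(4S)-7-methylocta-1,7-dien-4-yl]oxan-3-yl}oxy)silane F3. Ring-closing metathesis of F3 with the second-generation Hoveyda–Grubbs catalyst then closes the carbocycle and comes back to the route at 17.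

Step 9. Ionisation of the tertiary alcohol may end in proton loss (E1) instead of bromide capture, the acid may reopen the oxane through participation of the C-5 bromine, or bromide may enter on the wrong face. The fallback replaces acid-mediated ionisation by neutral O-activation and separates the deprotection. It sets out from 18, which is treated with 1-bromo-N,N,2-trimethylprop-1-en-1-amine (CH2Cl2, 0 °C), so that the alkoxy-iminium bromide ion pair collapses to the tertiary bromide without free acid. This should give triethyl({(2R,3R,5R)-5-bromo-2-[(1S,3R,4R)-4-bromo-3-chloro-4-methylcyclohexyl]-2,6,6-trimethyloxan-3-yl}oxy)silane F4. Desilylation of F4 with HF·pyridine (THF, 0 °C) comes back to the route at 19.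

Step 6. Opening at the hindered oxirane carbon may be so slow that base-induced isomerisation of the epoxide to an allylic alcohol takes over, and copper and magnesium salts carried into the second stage may deactivate the ruthenium carbene. The fallback builds the ring stepwise with isolation at each stage and makes the metathesis partner by olefination. It sets out from 12, which is opened with [2-(2-methyl-1,3-dioxolan-2-yl)ethyl]magnesium bromide and CuBr·SMe2 to give (4S,5R,6R)-5,9-dimethyl-4-[2-(2-methyl-1,3-dioxolan-2-yl)ethyl]-6-[(triethylsilyl)oxy]deca-1,8-dien-5-ol F1. Mild ketal hydrolysis (PPTS, wet acetone) gives (5S,6R,7R)-6-hydroxy-6,10-dimethyl-5-(prop-2-en-1-yl)-7-[(triethylsilyl)oxy]undec-9-en-2-one F2. Wittig methylenation of F2 (Ph3P=CH2, THF) gives 15 as an isolated compound, and ring-closing metathesis of purified 15 comes back to the route at 16.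

Further compounds
F1 | step 6 | (4S,5R,6R)-5,9-dimethyl-4-[2-(2-methyl-1,3-dioxolan-2-yl)ethyl]-6-[(triethylsilyl)oxy]deca-1,8-dien-5-ol | C=CC[C@H](CCC1(C)OCCO1)[C@@](C)(O)[C@H](O[Si](CC)(CC)CC)CC=C(C)C
F2 | step 6 | (5S,6R,7R)-6-hydroxy-6,10-dimethyl-5-(prop-2-en-1-yl)-7-[(triethylsilyl)oxy]undec-9-en-2-one | C=CC[C@H](CCC(C)=O)[C@@](C)(O)[C@H](O[Si](CC)(CC)CC)CC=C(C)C
F3 | step 7 | triethyl({(2R,3R,5R)-5-bromo-2,6,6-trimethyl-2-[(4S)-7-methylocta-1,7-dien-4-yl]oxan-3-yl}oxy)silane | CC1(C)O[C@](C)([C@H](CC=C)CCC(C)=C)[C@H](O[Si](CC)(CC)CC)C[C@H]1Br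
F4 | step 9 | triethyl({(2R,3R,5R)-5-bromo-2-[(1S,3R,4R)-4-bromo-3-chloro-4-methylcyclohexyl]-2,6,6-trimethyloxan-3-yl}oxy)silane | CC1(C)O[C@](C)([C@H]2CC[C@@](C)(Br)[C@H](Cl)C2)[C@H](O[Si](CC)(CC)CC)C[C@H]1Br
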